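Plakortolide R is disconnected at the O2–C3 bond of the 1,2-dioxane and at a temporary C7=C3 bond, so that C6, C5, C4, C3 and C7 sit in a cyclopentene on which hydroxyl-directed singlet-oxygen chemistry places the C6 hydroperoxide cis to the C4 oxygen. The key step exploits this 1,3-relationship of C4–O and C6–OO flanked by C3 and C7: ozonolysis cuts C7=C3, the C6 hydroperoxide captures the C3 aldehyde as the six-membered peroxyhemiacetal, and C7 is left as the aldehyde handle for the chain. Its precursor is the cis-configured 1,4-dimethylcyclopent-2-enyl hydroperoxide carrying the C4 oxygen as a triethylsilyl ether, so that only the hydroperoxide can add to a carbonyl group.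

Key step: step 7

Remark: atoms are numbered as in the target (C1 lactone carbonyl, C3 peroxy CH, C4 lactone C–O, C6 peroxy carbon, C7–C16 side chain); C3 of compounds 13–28 is carried as an epimer mixture because it becomes a planar cation in step 17, and the change of the C6 descriptor between 19 and 20 reflects CIP priorities only.

Step 1
Reactants: 1 (R)-2-methylglycidol; 2 isopropenylmagnesium bromide
Product: 3 (S)-2,4-dimethylpent-4-ene-1,2-diol
Conditions: 2 (2.5 equiv), CuBr·SMe2 (10 mol%), THF, −30 → 0 °C; aq NH4Cl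
Reagents that add atoms: none
Why: Copper-catalysed Grignard opening of the epoxide (SN2 at the unsubstituted ring carbon, one equivalent of 2 being spent on the hydroxyl proton) leaves the quaternary stereocentre untouched, so its configuration comes unchanged from 1.

Step 2
Reactants: 3 (S)-2,4-dimethylpent-4-ene-1,2-diol
Product: 5 (S)-2-methyl-2-(2-methylprop-2-en-1-yl)oxirane, via primary tosylate 4 (not isolated)
Conditions: NaH (2.2 equiv), THF, 0 °C; 1-tosylimidazole (1.05 equiv), 0 °C → rt; product kept as a solution (volatile)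
Reagents that add atoms: none
Why: One-pot diol-to-epoxide conversion in which the primary alkoxide is sulfonylated selectively and the tertiary alkoxide then displaces the tosylate (intramolecular Williamson etherification, 3-exo-tet); no bond to the stereocentre is broken.

Step 3
Reactants: 5 (S)-2-methyl-2-(2-methylprop-2-en-1-yl)oxirane; 6 vinylmagnesium bromide
Product: 7 (R)-2,4-dimethylhepta-1,6-dien-4-ol
Conditions: 6 (1.5 equiv), CuBr·SMe2 (10 mol%), THF, −40 → 0 °C; aq NH4Cl
Reagents that add atoms: none
Why: Copper-catalysed Grignard opening of a 2,2-disubstituted epoxide at its CH2 group gives the tertiary homoallylic alcohol with the stereocentre unchanged.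

Step 4
Reactants: 7 (R)-2,4-dimethylhepta-1,6-dien-4-ol
Product: 8 (R)-1,3-dimethylcyclopent-3-en-1-ol
Conditions: second-generation Grubbs catalyst RuCl2(=CHPh)(H2IMes)(PCy3) (2 mol%), CH2Cl2, 40 °C
Reagents that add atoms: none
Why: Ring-closing metathesis of a monosubstituted with a 1,1-disubstituted alkene forms the trisubstituted cyclopentene with loss of ethene and tolerates the free tertiary alcohol.

Step 5
Reactants: 8 (R)-1,3-dimethylcyclopent-3-en-1-ol
Product: 9 (1R,4S)-4-hydroxy-1,4-dimethylcyclopent-2-en-1-yl hydroperoxide (OOH cis to OH)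
Conditions: O2, visible light, tetraphenylporphyrin (cat.), CH2Cl2, −20 °C; cold chromatography, used promptly
Reagents that add atoms: dioxygen, O=O
Why: Schenck ene reaction of singlet oxygen in which oxygen bonds to the methyl-bearing alkene carbon (C3 of 8) while an allylic hydrogen on C5 is transferred and the double bond moves to C4=C5, the new stereocentre (C6 of the target) being set by attack on the ring face that carries the hydroxyl group, which hydrogen-bonds to the incoming oxygen in a non-polar medium and is also the face away from the C1 methyl; the secondary hydroperoxides from bonding at the other alkene carbon are expected by-products and are removed by chromatography.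

Step 6
Reactants: 9 (1R,4S)-4-hydroxy-1,4-dimethylcyclopent-2-en-1-yl hydroperoxide
Product: 11 (1R,4S)-1,4-dimethyl-4-[(triethylsilyl)oxy]cyclopent-2-en-1-yl hydroperoxide, via bis-silylated hydroperoxide 10 (not isolated)
Conditions: Et3SiOTf (2.4 equiv), 2,6-lutidine, CH2Cl2, −78 → 0 °C; then MeOH, K2CO3 (0.3 equiv), 0 °C
Reagents that add atoms: triethylsilyl trifluoromethanesulfonate, CC[Si](CC)(CC)OS(=O)(=O)C(F)(F)F
Why: The silyl triflate silylates both the tertiary alcohol and the hydroperoxide, and base-catalysed methanolysis then cleaves only the silyl peroxide, whose peroxide anion is by far the better leaving group, so that the C4 oxygen stays masked and cannot later form a five-membered lactol with the C7 aldehyde (standard silyl protection and selective desilylation).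

Step 7
Reactants: 11 (1R,4S)-1,4-dimethyl-4-[(triethylsilyl)oxy]cyclopent-2-en-1-yl hydroperoxide
Product: 13 (4S,6R)-3-hydroxy-4,6-dimethyl-4-[(triethylsilyl)oxy]-1,2-dioxane-6-carbaldehyde, via hydroperoxy dialdehyde 12 (not isolated)
Conditions: O3, CH2Cl2/MeOH (4:1), NaHCO3, −78 °C; then Me2S (2 equiv), −78 → 0 °C
Reagents that add atoms: ozone, [O-][O+]=O
Why: Ozone adds to the C7=C3 bond, the primary ozonide cycloreverts to an aldehyde and a carbonyl oxide, methanol traps the carbonyl oxide and Me2S reduces the trapped peroxide, so that both alkene carbons end as aldehydes in 12. The C6 hydroperoxide then adds to the C3 aldehyde, forming the O–C3 bond and the 1,2-dioxane ring (O1, O2, C3, C4, C5, C6) by a 6-exo-trig peroxyhemiacetalisation. The closest known reaction types are the ozonolysis of unsaturated hydroperoxides and the spontaneous cyclisation of γ-hydroperoxy aldehydes to 1,2-dioxan-3-ols. No fixed stereocentre is created: C3 is an equilibrating hemiacetal carbon that is made planar again in step 17, and C4 and C6 are not touched. The step needs chemoselectivity for closure onto C3, which the substrate secures because addition of the hydroperoxide to C7 would give a four-membered ring and the C4 oxygen is silylated, so that no five-membered lactol to C7 can compete. It also needs the hydroperoxide to survive the reductive work-up, which is secured by the much faster reduction of the methanol-trapped carbonyl oxide and by capture of the tertiary hydroperoxide as a cyclic peroxyhemiacetal that Me2S does not reduce.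

Step 8
Reactants: 13 (4S,6R)-3-hydroxy-4,6-dimethyl-4-[(triethylsilyl)oxy]-1,2-dioxane-6-carbaldehyde
Product: 14 (4S,6R)-4,6-dimethyl-3,4-bis[(triethylsilyl)oxy]-1,2-dioxane-6-carbaldehyde
Conditions: Et3SiOTf (1.2 equiv), 2,6-lutidine, CH2Cl2, −78 °C
Reagents that add atoms: triethylsilyl trifluoromethanesulfonate, CC[Si](CC)(CC)OS(=O)(=O)C(F)(F)F
Why: Silylation of the peroxyhemiacetal hydroxyl (standard silyl ether formation with a non-nucleophilic base) locks the ring against base-induced opening to a hydroperoxide and a second aldehyde, while the C7 aldehyde, which has no α-hydrogen, is untouched.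

Step 9
Reactants: 15 6-bromohexan-1-ol
Product: 16 [(6-bromohexyl)oxy](tert-butyl)dimethylsilane
Conditions: t-BuMe2SiCl, imidazole, CH2Cl2, rt
Reagents that add atoms: tert-butyldimethylsilyl chloride, CC(C)(C)[Si](C)(C)Cl
Why: Standard silyl protection of the primary alcohol.

Step 10
Reactants: 16 [(6-bromohexyl)oxy](tert-butyl)dimethylsilane
Product: 17 {6-[(tert-butyldimethylsilyl)oxy]hexyl}triphenylphosphonium bromide
Conditions: PPh3, MeCN, 80 °C; recrystallised free of PPh3
Reagents that add atoms: triphenylphosphine, c1ccc(cc1)P(c1ccccc1)c1ccccc1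
Why: SN2 quaternisation of triphenylphosphine by the primary bromide gives the Wittig salt.

Step 11
Reactants: 14 (4S,6R)-4,6-dimethyl-3,4-bis[(triethylsilyl)oxy]-1,2-dioxane-6-carbaldehyde; 17 {6-[(tert-butyldimethylsilyl)oxy]hexyl}triphenylphosphonium bromide
Product: 19 tert-butyl({(6Z)-7-[(4S,6R)-4,6-dimethyl-3,4-bis(triethylsilyloxy)-1,2-dioxan-6-yl]hept-6-en-1-yl}oxy)dimethylsilane, via phosphonium ylide 18 (not isolated)
Conditions: 17 (1.3 equiv), NaN(SiMe3)2 (1.25 equiv), THF, −78 → 0 °C; ylide added to 14, THF, −78 °C → rt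
Reagents that add atoms: none
Why: Wittig olefination with a non-stabilised, salt-free ylide proceeds through an oxaphosphetane without a free alkoxide next to the peroxide, the capped peroxyacetal and the dialkyl peroxide are inert to the ylide at low temperature, and the alkene geometry (mainly Z) is irrelevant because the double bond is reduced next.

Step 12
Reactants: 19 tert-butyl({(6Z)-7-[(4S,6R)-4,6-dimethyl-3,4-bis(triethylsilyloxy)-1,2-dioxan-6-yl]hept-6-en-1-yl}oxy)dimethylsilane
Product: 20 tert-butyl({7-[(4S,6S)-4,6-dimethyl-3,4-bis(triethylsilyloxy)-1,2-dioxan-6-yl]heptyl}oxy)dimethylsilane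
Conditions: 2-nitrobenzenesulfonylhydrazide (excess, in portions), Et3N, CH2Cl2, rt
Reagents that add atoms: none
Why: Diimide, formed in situ from the sulfonylhydrazide, transfers two hydrogens to the C7=C8 bond in a concerted syn fashion and does not reduce the O–O bond, which catalytic hydrogenation would cleave.

Step 13
Reactants: 20 tert-butyl({7-[(4S,6S)-4,6-dimethyl-3,4-bis(triethylsilyloxy)-1,2-dioxan-6-yl]heptyl}oxy)dimethylsilane
Product: 22 7-[(4S,6S)-4-hydroxy-3-methoxy-4,6-dimethyl-1,2-dioxan-6-yl]heptan-1-ol, via desilylated peroxyhemiacetal 21 (not isolated)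
Conditions: p-TsOH·H2O (0.2 equiv), MeOH, 0 °C → rt; Et3N quench
Reagents that add atoms: methanol, CO
Why: Acid-catalysed methanolysis removes the three silyl groups and converts the liberated peroxyhemiacetal into the methyl peroxyacetal (Fischer-type acetalisation), which is unambiguous at this stage because no aldehyde is left in the molecule.

Step 14
Reactants: 22 7-[(4S,6S)-4-hydroxy-3-methoxy-4,6-dimethyl-1,2-dioxan-6-yl]heptan-1-ol
Product: 23 7-[(4S,6S)-4-hydroxy-3-methoxy-4,6-dimethyl-1,2-dioxan-6-yl]heptanal
Conditions: Dess–Martin periodinane (1.3 equiv), NaHCO3, CH2Cl2, 0 °C → rt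
Reagents that add atoms: none
Why: Dess–Martin oxidation converts the primary alcohol to the aldehyde under buffered, non-reducing conditions that leave the tertiary alcohol and the peroxide untouched.

Step 15
Reactants: 23 7-[(4S,6S)-4-hydroxy-3-methoxy-4,6-dimethyl-1,2-dioxan-6-yl]heptanal; 24 diethyl (E)-cinnamylphosphonate
Product: 26 (4S,6S)-3-methoxy-4,6-dimethyl-6-[(7E,9E)-10-phenyldeca-7,9-dien-1-yl]-1,2-dioxan-4-ol, via lithiated phosphonate 25 (not isolated)
Conditions: 24 (2.2 equiv), LiN(SiMe3)2 (2.1 equiv), THF, −78 °C; then 23, −78 °C → rt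
Reagents that add atoms: none
Why: Horner–Wadsworth–Emmons olefination with the lithiated allylic phosphonate forms the C13=C14 bond with E selectivity and keeps the E styryl bond, giving the E,E-diene, while the methyl peroxyacetal is stable to the base and the lactone does not yet exist.

Step 16
Reactants: 26 (4S,6S)-3-methoxy-4,6-dimethyl-6-[(7E,9E)-10-phenyldeca-7,9-dien-1-yl]-1,2-dioxan-4-ol
Product: 27 (4S,6S)-3-methoxy-4,6-dimethyl-6-[(7E,9E)-10-phenyldeca-7,9-dien-1-yl]-1,2-dioxan-4-yl acetate
Conditions: Ac2O, Et3N, DMAP, CH2Cl2, rt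
Reagents that add atoms: acetic anhydride, CC(=O)OC(C)=O
Why: DMAP-catalysed acylation of the tertiary alcohol installs the acetate whose carbonyl and methyl carbons become C1 and C2.

Step 17
Reactants: 27 (4S,6S)-3-methoxy-4,6-dimethyl-6-[(7E,9E)-10-phenyldeca-7,9-dien-1-yl]-1,2-dioxan-4-yl acetate
Product: 29 plakortolide R, via silyl ketene acetal 28 (not isolated)
Conditions: LiN(i-Pr)2 (1.2 equiv), Me3SiCl (1.5 equiv), THF, −78 °C; solvent exchange to CH2Cl2; Me3SiOTf (0.3 equiv), 2,6-di-tert-butyl-4-methylpyridine (0.1 equiv), −78 → −40 °C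
Reagents that add atoms: none
Why: Kinetic enolisation with in situ O-silylation gives the silyl ketene acetal (as in Ireland–Claisen practice), and Me3SiOTf then ionises the methyl peroxyacetal to a peroxycarbenium ion that the tethered ketene acetal attacks in an intramolecular Mukaiyama-type addition, a reaction type known for silyl ketene acetals and 3-alkoxy-1,2-dioxanes; the three-atom tether from the C4 oxygen can reach only the face of C3 syn to that oxygen, so the five-membered lactone forms cis-fused and the C3 stereocentre is set by C4.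

Compound list
1 | (R)-2-methylglycidol | OC[C@]1(C)CO1 | starting material
2 | isopropenylmagnesium bromide | CC(=C)[Mg]Br | starting material
3 | (S)-2,4-dimethylpent-4-ene-1,2-diol | C=C(C)C[C@](C)(O)CO | intermediate
4 | (S)-2-hydroxy-2,4-dimethylpent-4-en-1-yl 4-methylbenzenesulfonate | C=C(C)C[C@](C)(O)COS(=O)(=O)c1ccc(C)cc1 | intermediate (not isolated)
5 | (S)-2-methyl-2-(2-methylprop-2-en-1-yl)oxirane | C=C(C)C[C@@]1(C)CO1 | intermediate
6 | vinylmagnesium bromide | C=C[Mg]Br | starting material
7 | (R)-2,4-dimethylhepta-1,6-dien-4-ol | C=C(C)C[C@](C)(O)CC=C | intermediate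
8 | (R)-1,3-dimethylcyclopent-3-en-1-ol | CC1=CC[C@@](C)(O)C1 | intermediate
9 | (1R,4S)-4-hydroxy-1,4-dimethylcyclopent-2-en-1-yl hydroperoxide | C[C@]1(OO)C=C[C@@](C)(O)C1 | intermediate
10 | triethyl({(1S,4R)-1,4-dimethyl-4-[(triethylsilyl)peroxy]cyclopent-2-en-1-yl}oxy)silane | C[C@]1(OO[Si](CC)(CC)CC)C=C[C@@](C)(O[Si](CC)(CC)CC)C1 | intermediate (not isolated)
11 | (1R,4S)-1,4-dimethyl-4-[(triethylsilyl)oxy]cyclopent-2-en-1-yl hydroperoxide | C[C@]1(OO)C=C[C@@](C)(O[Si](CC)(CC)CC)C1 | intermediate
12 | (2R,4S)-2-hydroperoxy-2,4-dimethyl-4-[(triethylsilyl)oxy]pentanedial | C[C@](OO)(C=O)C[C@](C)(O[Si](CC)(CC)CC)C=O | intermediate (not isolated)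
13 | (4S,6R)-3-hydroxy-4,6-dimethyl-4-[(triethylsilyl)oxy]-1,2-dioxane-6-carbaldehyde | C[C@]1(C=O)C[C@](C)(O[Si](CC)(CC)CC)C(O)OO1 | intermediate
14 | (4S,6R)-4,6-dimethyl-3,4-bis[(triethylsilyl)oxy]-1,2-dioxane-6-carbaldehyde | C[C@]1(C=O)C[C@](C)(O[Si](CC)(CC)CC)C(O[Si](CC)(CC)CC)OO1 | intermediate
15 | 6-bromohexan-1-ol | OCCCCCCBr | starting material
16 | [(6-bromohexyl)oxy](tert-butyl)dimethylsilane | CC(C)(C)[Si](C)(C)OCCCCCCBr | intermediate
17 | {6-[(tert-butyldimethylsilyl)oxy]hexyl}triphenylphosphonium bromide | CC(C)(C)[Si](C)(C)OCCCCCC[P+](c1ccccc1)(c1ccccc1)c1ccccc1.[Br-] | intermediate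
18 | {6-[(tert-butyldimethylsilyl)oxy]hexylidene}triphenylphosphorane | CC(C)(C)[Si](C)(C)OCCCCCC=P(c1ccccc1)(c1ccccc1)c1ccccc1 | intermediate (not isolated)
19 | tert-butyl({(6Z)-7-[(4S,6R)-4,6-dimethyl-3,4-bis(triethylsilyloxy)-1,2-dioxan-6-yl]hept-6-en-1-yl}oxy)dimethylsilane | C[C@]1(/C=C\CCCCCO[Si](C)(C)C(C)(C)C)C[C@](C)(O[Si](CC)(CC)CC)C(O[Si](CC)(CC)CC)OO1 | intermediate
20 | tert-butyl({7-[(4S,6S)-4,6-dimethyl-3,4-bis(triethylsilyloxy)-1,2-dioxan-6-yl]heptyl}oxy)dimethylsilane | C[C@]1(CCCCCCCO[Si](C)(C)C(C)(C)C)C[C@](C)(O[Si](CC)(CC)CC)C(O[Si](CC)(CC)CC)OO1 | intermediate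
21 | 7-[(4S,6S)-3,4-dihydroxy-4,6-dimethyl-1,2-dioxan-6-yl]heptan-1-ol | C[C@]1(CCCCCCCO)C[C@](C)(O)C(O)OO1 | intermediate (not isolated)
22 | 7-[(4S,6S)-4-hydroxy-3-methoxy-4,6-dimethyl-1,2-dioxan-6-yl]heptan-1-ol | C[C@]1(CCCCCCCO)C[C@](C)(O)C(OC)OO1 | intermediate
23 | 7-[(4S,6S)-4-hydroxy-3-methoxy-4,6-dimethyl-1,2-dioxan-6-yl]heptanal | C[C@]1(CCCCCCC=O)C[C@](C)(O)C(OC)OO1 | intermediate
24 | diethyl (E)-cinnamylphosphonate | CCOP(=O)(OCC)C/C=C/c1ccccc1 | starting material
25 | lithium salt of diethyl (E)-cinnamylphosphonate (α-carbanion) | CCOP(=O)(OCC)[CH-]/C=C/c1ccccc1.[Li+] | intermediate (not isolated)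
26 | (4S,6S)-3-methoxy-4,6-dimethyl-6-[(7E,9E)-10-phenyldeca-7,9-dien-1-yl]-1,2-dioxan-4-ol | C[C@]1(CCCCCC/C=C/C=C/c2ccccc2)C[C@](C)(O)C(OC)OO1 | intermediate
27 | (4S,6S)-3-methoxy-4,6-dimethyl-6-[(7E,9E)-10-phenyldeca-7,9-dien-1-yl]-1,2-dioxan-4-yl acetate | C[C@]1(CCCCCC/C=C/C=C/c2ccccc2)C[C@](C)(OC(C)=O)C(OC)OO1 | intermediate
28 | [(1-{[(4S,6S)-3-methoxy-4,6-dimethyl-6-[(7E,9E)-10-phenyldeca-7,9-dien-1-yl]-1,2-dioxan-4-yl]oxy}ethenyl)oxy]trimethylsilane | C[C@]1(CCCCCC/C=C/C=C/c2ccccc2)C[C@](C)(OC(=C)O[Si](C)(C)C)C(OC)OO1 | intermediate (not isolated)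
29 | plakortolide R | C[C@]1(CCCCCC/C=C/C=C/c2ccccc2)C[C@]2(C)OC(=O)C[C@@H]2OO1 | target

Total step count: 17. Longest linear sequence: 15 steps (steps 1–8 and 11–17); steps 9 and 10 prepare the Wittig salt.

Steps most likely to fail

Step 17 (lactone closure). What may go wrong: O-silylation of the hindered tertiary acetate enolate may be incomplete (C-silylation, or loss of the ketene acetal during solvent exchange), so that the peroxycarbenium ion is generated without a partner and fragments. The fallback sets out from alcohol 26 (step 16 is skipped) and brings in C1 and C2 with an external nucleophile. tert-Butyl[(1-methoxyethenyl)oxy]dimethylsilane and Me3SiOTf in CH2Cl2 at −78 °C (intermolecular Mukaiyama-type addition to the peroxycarbenium ion) should give methyl 2-[(3S,4S,6S)-4-hydroxy-4,6-dimethyl-6-[(7E,9E)-10-phenyldeca-7,9-dien-1-yl]-1,2-dioxan-3-yl]acetate F1 together with its C3 epimer. Catalytic p-TsOH in CH2Cl2 then lactonises F1, the only epimer that can close, and the route is rejoined at 29; the other epimer is separated. The price is that C3 is no longer set by a tether.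

Step 7 (key step). What may go wrong: the tertiary hydroperoxide may be lost before it closes the ring, by reduction during the work-up or by fragmentation of a carbonyl oxide formed next to it. The fallback separates the cleavage from the ring closure. From 11, 2-methoxypropene and PPTS in CH2Cl2 mask the hydroperoxide as the peroxyketal triethyl{[(1S,4R)-4-[(2-methoxypropan-2-yl)peroxy]-1,4-dimethylcyclopent-2-en-1-yl]oxy}silane F2. Ozonolysis (O3, CH2Cl2/MeOH, −78 °C; Me2S) then gives (2R,4S)-2-[(2-methoxypropan-2-yl)peroxy]-2,4-dimethyl-4-[(triethylsilyl)oxy]pentanedial F3, a dialkyl peroxide that the reductant does not touch. Brief treatment with AcOH/H2O/THF at 0 °C removes the ketal, the liberated hydroperoxide closes onto C3, and the route is rejoined at 13.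

Step 13 (global solvolysis and peroxyacetal exchange). What may go wrong: acetalisation at C3 is slowed by the neighbouring C4 oxygen, so the reaction may stall at the peroxyhemiacetal or drift to open-chain hydroperoxy acetals under prolonged protic acid. The fallback exchanges under aprotic Lewis-acid conditions before any silyl ether is removed. From 20, MeOSiMe3 and catalytic Me3SiOTf (CH2Cl2, −78 °C) should convert the silyl peroxyacetal through the peroxycarbenium ion into tert-butyl({7-[(4S,6S)-3-methoxy-4,6-dimethyl-4-[(triethylsilyl)oxy]-1,2-dioxan-6-yl]heptyl}oxy)dimethylsilane F4. HF·pyridine in THF then removes both silyl ethers and the route is rejoined at 22.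

Further compounds
F1 | step 17 | methyl 2-[(3S,4S,6S)-4-hydroxy-4,6-dimethyl-6-[(7E,9E)-10-phenyldeca-7,9-dien-1-yl]-1,2-dioxan-3-yl]acetate | C[C@]1(CCCCCC/C=C/C=C/c2ccccc2)C[C@](C)(O)[C@H](CC(=O)OC)OO1
F2 | step 7 | triethyl{[(1S,4R)-4-[(2-methoxypropan-2-yl)peroxy]-1,4-dimethylcyclopent-2-en-1-yl]oxy}silane | C[C@]1(OOC(C)(C)OC)C=C[C@@](C)(O[Si](CC)(CC)CC)C1
F3 | step 7 | (2R,4S)-2-[(2-methoxypropan-2-yl)peroxy]-2,4-dimethyl-4-[(triethylsilyl)oxy]pentanedial | C[C@](OOC(C)(C)OC)(C=O)C[C@](C)(O[Si](CC)(CC)CC)C=O
F4 | step 13 | tert-butyl({7-[(4S,6S)-3-methoxy-4,6-dimethyl-4-[(triethylsilyl)oxy]-1,2-dioxan-6-yl]heptyl}oxy)dimethylsilane | C[C@]1(CCCCCCCO[Si](C)(C)C(C)(C)C)C[C@](C)(O[Si](CC)(CC)CC)C(OC)OO1
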